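**Assumptions:** The target has no sp3 stereocentres, so "single enantiomer" is automatically satisfied. The only stereochemical elements are the three E trisubstituted alkenes, which I re-read from the SMILES. The skeleton is 4-hydroxycoumarin carrying a C3 (2E,6E)-farnesyl chain whose ω-methyl is now E-CH2OBz. I assume commercial (2E,6E)-farnesol.

## Retrosynthesis
- Disconnect C3 of the coumarin from C1 of the chain by Pd-catalysed Tsuji–Trost C-allylation of 4-hydroxycoumarin. The allyl donor is the C1 methyl carbonate of the ω-benzoyloxy-farnesyl unit, which ionises much faster than the allylic benzoate at the other end.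
- The ω-benzoate comes from benzoylation of an ω-allylic alcohol.
- That alcohol comes from Sharpless/Riley SeO2–TBHP oxidation of the terminal E-methyl of farnesyl methyl carbonate.
- The carbonate is made from commercial (E,E)-farnesol.
- No ring is formed, because the coumarin is purchased intact.

## Route

**Step 1**
Reactants: 1 (2E,6E)-farnesol; 2 methyl chloroformate
Product: 3 (2E,6E)-farnesyl methyl carbonate
Conditions: ClCO2Me (1.2 equiv), pyridine, CH2Cl2, 0 °C → rt
Reagents that add atoms: methyl chloroformate, COC(=O)Cl
Why: Pyridine-mediated acylation of the primary alcohol installs a Pd-labile leaving group and does not touch the alkenes, so the E geometry is kept.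

**Step 2**
Reactants: 3 farnesyl methyl carbonate; 4 tert-butyl hydroperoxide
Product: 5 (2E,6E,10E)-12-hydroxyfarnesyl methyl carbonate
Conditions: SeO2 (5 mol%), TBHP (70% aq., ~2 equiv), salicylic acid (cat.), CH2Cl2, rt; chromatographic separation from aldehyde and minor regioisomers
Reagents that add atoms: TBHP, CC(C)(C)OO (the oxygen source; SeO2 is catalytic)
Why: Riley/Sharpless allylic oxidation proceeds by a SeO2 ene reaction and a [2,3]-sigmatropic shift. It occurs at the most electron-rich, least hindered alkene (the terminal trisubstituted one), since the C2=C3 alkene is deactivated by the carbonate. The chair-like transition state oxidises the methyl trans to the chain, so the new CH2OH is E. No sp3 stereocentre is created.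

**Step 3**
Reactants: 5 12-hydroxy carbonate; 6 benzoyl chloride
Product: 7 (2E,6E,10E)-12-benzoyloxyfarnesyl methyl carbonate
Conditions: BzCl (1.3 equiv), pyridine, DMAP (cat.), CH2Cl2, 0 °C → rt
Reagents that add atoms: benzoyl chloride, O=C(Cl)c1ccccc1
Why: Standard DMAP-catalysed O-acylation of a primary alcohol. The methyl carbonate and all three alkenes are unaffected.

**Step 4**
Reactants: 7 benzoyloxy carbonate; 8 4-hydroxycoumarin
Product: 9 E-ω-benzoyloxyferulenol (target)
Conditions: Pd(PPh3)4 (5 mol%), MeCN (or THF), 50 °C
Reagents that add atoms: none beyond reactant 8 (the by-products are CO2 and MeOH)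
Why: Tsuji–Trost allylation. Pd(0) ionises the allylic carbonate selectively over the benzoate and releases CO2 and methoxide. The acidic 4-hydroxycoumarin (pKa ~4) immediately quenches the methoxide, so the benzoate is not transesterified. The resulting coumarinate attacks the π-allyl at the unhindered primary terminus (linear selectivity). Any O-allyl product re-ionises and funnels to the thermodynamic C3 product. The syn-π-allyl keeps the E geometry of C2=C3, and the remote E alkenes are untouched.

**Checks performed**
- **Structure:** The chain from the coumarin C3 is CH2–CH=C(Me)–CH2CH2–CH=C(Me)–CH2CH2–CH=C(Me)–CH2OBz with all three alkenes E, matching the target SMILES.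
- **Atom balance:** 7 = 5 + PhCO − H. Product 9 = 7 + 8 − CO2 − MeOH.
- **Functional-group survival:**
  - Step 2: the carbonate and the other alkenes survive.
  - Step 3: the carbonate survives.
  - Step 4: the benzoate survives.
- **Stereochemistry:** The E alkenes are present in the farnesol and are not scrambled later. The only new alkene-related stereochemical event is the E-selective oxidation in step 2.

## Compound list
1 | (2E,6E)-farnesol | CC(C)=CCC/C(C)=C/CC/C(C)=C/CO | starting material
2 | methyl chloroformate | COC(=O)Cl | starting material (reagent)
3 | (2E,6E)-farnesyl methyl carbonate | COC(=O)OC/C=C(\C)CC/C=C(\C)CC/C=C(C)C | intermediate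
4 | tert-butyl hydroperoxide | CC(C)(C)OO | starting material (reagent)
5 | (2E,6E,10E)-12-hydroxyfarnesyl methyl carbonate | COC(=O)OC/C=C(\C)CC/C=C(\C)CC/C=C(\C)CO | intermediate
6 | benzoyl chloride | O=C(Cl)c1ccccc1 | starting material (reagent)
7 | (2E,6E,10E)-12-benzoyloxyfarnesyl methyl carbonate | COC(=O)OC/C=C(\C)CC/C=C(\C)CC/C=C(\C)COC(=O)c1ccccc1 | intermediate
8 | 4-hydroxycoumarin | Oc1cc(=O)oc2ccccc12 | starting material
9 | E-ω-benzoyloxyferulenol | C/C(=C\CC/C(C)=C/Cc1c(O)c2ccccc2oc1=O)CC/C=C(\C)COC(=O)c1ccccc1 | target

**Total steps:** 4. **Longest linear sequence:** 4 steps (1 → 3 → 5 → 7 → 9).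

## Three steps most likely to fail
1. **Step 2 (SeO2 oxidation):** The yield is moderate (~30–40%). Over-oxidation to the aldehyde and oxidation at C7-Me are the competing pathways.
   - Fallback (different approach): Cleave the terminal alkene of farnesyl acetate through the terminal epoxide (NBS/H2O, then K2CO3, then H5IO6) to give the C10 aldehyde. Then do E-selective Wittig olefination with Ph3P=C(Me)CHO and NaBH4 reduction to build the E-CH2OH terminus. The acetate would then be swapped to the carbonate or bromide route.
2. **Step 4 (Tsuji–Trost with 4-hydroxycoumarin):** The risks are O- versus C-allylation, branched regioisomer, partial E/Z erosion, and ionisation of the ω-benzoate.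
   - Fallback (different approach): Use SN2 alkylation instead of Pd. Prepare the 12-hydroxyfarnesyl acetate, benzoylate it, and cleave the acetate selectively (K2CO3/MeOH at 0 °C or lipase). Convert the resulting allylic alcohol to the bromide (PPh3/CBr4) and alkylate 4-hydroxycoumarin with mild base (Et3N or NaHCO3).
3. **Step 3 (benzoylation of the allylic alcohol):** Pyridinium chloride can convert allylic alcohols or their activated derivatives to the allylic chloride, which would lower the yield.
   - Fallback (different approach): Install the benzoate by Mitsunobu esterification with PhCO2H/PPh3/DIAD. This is a different mechanism and avoids acyl chloride and chloride ions.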